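**Plan**

1. Retrosynthesis: CO2 is taken out of the lactone across O–C6 and C11–C12, leaving a ten-membered C6 allylic acetate with an alkenylboronate at C11. The carbocycle is then cut at C6–C7 (enal plus alkynyl epoxide), and the chain at C1=C10 (Wittig) and C3–C4 (Negishi).
2. Forward: a C7 piece from but-2-yne-1,4-diol and a C5 piece from (E)-pent-2-en-4-yn-1-ol are joined at C1=C10. The ten-membered ring is closed at C6–C7 by a palladium/indium propargylation, and the five-membered lactone is closed last with CO2.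
3. Enabling feature: C6 is the allylic terminus of the C4=C5 ring alkene and lies 1,3 to the vinylic carbon C11 across C7. An alkenylcopper at C11 can therefore take up CO2, and the carboxylate can close on a C4–C5–C6 π-allyl palladium complex in the same flask.
4. Stereochemistry: C7 and C8 come from a Sharpless epoxidation (C8–O kept, C7–O replaced with inversion). C6 comes from a 1,3-anti Evans–Tishchenko reduction that also installs the C8 isovalerate, and the cis ring fusion from double inversion at C6. Alkene geometry comes from hydroxyl-directed hydroalumination/iodination (C4=C5) and an E-selective Wittig reaction (C1=C10).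
5. Remark: germacrane numbering is used throughout (C12 lactone carbonyl, C13 exocyclic methylene, C14 aldehyde carbon, C15 hydroxymethyl carbon). The target is made as drawn, (6R,7S,8R), with both ring alkenes E by the CIP rules, which places C2/C9 and C3/C6 cis in the ring.

Key step: step 17

**Step 1**
Reactants: 1 but-2-yne-1,4-diol
Product: 2 4-[(tert-butyldiphenylsilyl)oxy]but-2-yn-1-ol
Conditions: NaH, TBDPSCl, THF, 0 °C to rt (diol in excess)
Reagents that add atoms: tert-butyl(chloro)diphenylsilane, CC(C)(C)[Si](Cl)(c1ccccc1)c1ccccc1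
Why: Monosilylation of a symmetrical diol through its mono-sodium alkoxide (silyl ether formation); no stereocenter is involved.

**Step 2**
Reactants: 2 4-[(tert-butyldiphenylsilyl)oxy]but-2-yn-1-ol
Product: 3 (Z)-4-[(tert-butyldiphenylsilyl)oxy]-3-iodobut-2-en-1-ol
Conditions: NaAlH2(OCH2CH2OMe)2, THF, 0 °C; then I2, −78 °C to 0 °C
Reagents that add atoms: iodine, II
Why: Hydroxyl-directed trans-hydroalumination of the propargylic alcohol puts aluminium on the distal alkyne carbon cis to the CH2O group, and iodinolysis with retention should give the (Z)-iodide that fixes the ring-cis geometry of the later C4=C5 bond.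

**Step 3**
Reactants: 3 (Z)-4-[(tert-butyldiphenylsilyl)oxy]-3-iodobut-2-en-1-ol; 4 (3-ethoxy-3-oxopropyl)zinc bromide
Product: 5 ethyl (E)-4-{[(tert-butyldiphenylsilyl)oxy]methyl}-6-hydroxyhex-4-enoate
Conditions: BrZnCH2CH2CO2Et (excess), Pd(PPh3)4 (cat.), THF, 50 °C
Reagents that add atoms: none
Why: Negishi sp2–sp3 cross-coupling proceeds with retention of alkene geometry, so C3 should enter cis to C6, and the free hydroxyl is tolerated by the organozinc reagent.

**Step 4**
Reactants: 5 ethyl (E)-4-{[(tert-butyldiphenylsilyl)oxy]methyl}-6-hydroxyhex-4-enoate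
Product: 6 (E)-4-{[(tert-butyldiphenylsilyl)oxy]methyl}-6-hydroxyhex-4-enal
Conditions: iBu2AlH, CH2Cl2, −78 °C; Rochelle salt work-up
Reagents that add atoms: none
Why: Partial reduction of the ester by iBu2AlH should stop at the aldehyde because the tetrahedral aluminium hemiacetal is stable at low temperature.

**Step 5**
Reactants: 7 (E)-pent-2-en-4-yn-1-ol
Product: 8 [(2R,3R)-3-ethynyloxiran-2-yl]methanol
Conditions: Ti(OiPr)4 (cat.), D-(−)-diethyl tartrate, tBuOOH, 4 Å MS, CH2Cl2, −20 °C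
Reagents that add atoms: tert-butyl hydroperoxide, CC(C)(C)OO
Why: Sharpless asymmetric epoxidation of the (E)-allylic alcohol with the D-tartrate ligand should deliver oxygen to the face that gives the (2R,3R) trans-epoxide, which sets C8 (retained later) and the C7–O bond (replaced later with inversion).

**Step 6**
Reactants: 8 [(2R,3R)-3-ethynyloxiran-2-yl]methanol
Product: 9 (2R,3S)-2-ethynyl-3-(iodomethyl)oxirane
Conditions: I2, PPh3, imidazole, Et2O/MeCN, 0 °C
Reagents that add atoms: iodine, II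
Why: Appel-type iodination of the primary alcohol (Garegg–Samuelsson conditions) leaves the epoxide and alkyne untouched, and no stereocenter is affected (the descriptor change is formal).

**Step 7**
Reactants: 9 (2R,3S)-2-ethynyl-3-(iodomethyl)oxirane; 10 N-methoxy-N-methyl-2-(triphenyl-λ5-phosphanylidene)acetamide
Product: 12 3-[(2R,3R)-3-ethynyloxiran-2-yl]-N-methoxy-N-methyl-2-(triphenyl-λ5-phosphanylidene)propanamide, via phosphonium iodide 11 (not isolated)
Conditions: MeCN, 60 °C; then aq NaOH, CH2Cl2, 0 °C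
Reagents that add atoms: none
Why: SN2 C-alkylation of the amide-stabilised ylide by the primary iodide gives a phosphonium salt that is deprotonated to the α-substituted stabilised ylide, with the epoxide centres untouched.

**Step 8**
Reactants: 6 (E)-4-{[(tert-butyldiphenylsilyl)oxy]methyl}-6-hydroxyhex-4-enal; 12 3-[(2R,3R)-3-ethynyloxiran-2-yl]-N-methoxy-N-methyl-2-(triphenyl-λ5-phosphanylidene)propanamide
Product: 13 (2E,6E)-6-{[(tert-butyldiphenylsilyl)oxy]methyl}-2-{[(2R,3R)-3-ethynyloxiran-2-yl]methyl}-8-hydroxy-N-methoxy-N-methylocta-2,6-dienamide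
Conditions: CH2Cl2, 40 °C
Reagents that add atoms: none
Why: Wittig olefination with an α-branched, amide-stabilised ylide is E-selective, so C2 should end up trans to the carbonyl carbon C14 and therefore cis to C9 as the ring requires.

**Step 9**
Reactants: 13 (2E,6E)-6-{[(tert-butyldiphenylsilyl)oxy]methyl}-2-{[(2R,3R)-3-ethynyloxiran-2-yl]methyl}-8-hydroxy-N-methoxy-N-methylocta-2,6-dienamide
Product: 14 (2E,6E)-6-{[(tert-butyldiphenylsilyl)oxy]methyl}-2-{[(2R,3R)-3-ethynyloxiran-2-yl]methyl}-8-hydroxyocta-2,6-dienal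
Conditions: iBu2AlH (excess), THF, −78 °C
Reagents that add atoms: none
Why: Reduction of the Weinreb amide stops at the aldehyde through the chelated tetrahedral intermediate, which distinguishes C14 (aldehyde) from the still free C6 alcohol.

**Step 10**
Reactants: 14 (2E,6E)-6-{[(tert-butyldiphenylsilyl)oxy]methyl}-2-{[(2R,3R)-3-ethynyloxiran-2-yl]methyl}-8-hydroxyocta-2,6-dienal
Product: 15 (2E,6E)-3-{[(tert-butyldiphenylsilyl)oxy]methyl}-7-(dimethoxymethyl)-8-[(2R,3R)-3-ethynyloxiran-2-yl]octa-2,6-dien-1-ol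
Conditions: HC(OMe)3, CeCl3·7H2O (cat.), MeOH, 0 °C to rt
Reagents that add atoms: trimethyl orthoformate, COC(OC)OC
Why: Cerium-catalysed acetalisation under near-neutral conditions should mask the C14 enal without opening the alkynyl epoxide, so that only C6 can later act as the aldehyde electrophile.

**Step 11**
Reactants: 15 (2E,6E)-3-{[(tert-butyldiphenylsilyl)oxy]methyl}-7-(dimethoxymethyl)-8-[(2R,3R)-3-ethynyloxiran-2-yl]octa-2,6-dien-1-ol
Product: 16 (2E,6E)-3-{[(tert-butyldiphenylsilyl)oxy]methyl}-7-(dimethoxymethyl)-8-[(2R,3R)-3-ethynyloxiran-2-yl]octa-2,6-dienal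
Conditions: MnO2 (excess), CH2Cl2, rt
Reagents that add atoms: none
Why: MnO2 oxidises only the primary allylic alcohol to the enal (allylic oxidation) and leaves epoxide, alkyne and acetal alone.

**Step 12**
Reactants: 16 (2E,6E)-3-{[(tert-butyldiphenylsilyl)oxy]methyl}-7-(dimethoxymethyl)-8-[(2R,3R)-3-ethynyloxiran-2-yl]octa-2,6-dienal
Product: 17 (1R,2S,3S,4E,8E)-5-{[(tert-butyldiphenylsilyl)oxy]methyl}-9-(dimethoxymethyl)-2-ethynylcyclodeca-4,8-diene-1,3-diol
Conditions: Pd(PPh3)4 (cat.), InI, THF/DMPU, high dilution (slow addition), rt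
Reagents that add atoms: none
Why: Zerovalent palladium opens the alkynyl epoxide by anti SN2′ oxidative addition, indium monoiodide turns the allenylpalladium alkoxide into an allenylindium species, and SE2′ addition through a closed transition state to the C6 aldehyde closes the ten-membered ring at C6–C7 with net inversion at C7 and retention of the C8 oxygen (umpolung propargylation, the propargyl counterpart of metal-mediated allylation ring closures onto enals); the C6 carbinol is expected as the 6S epimer, but either epimer serves because this centre is erased in step 13.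

**Step 13**
Reactants: 17 (1R,2S,3S,4E,8E)-5-{[(tert-butyldiphenylsilyl)oxy]methyl}-9-(dimethoxymethyl)-2-ethynylcyclodeca-4,8-diene-1,3-diol
Product: 18 (2E,6E,9R,10S)-3-{[(tert-butyldiphenylsilyl)oxy]methyl}-7-(dimethoxymethyl)-10-ethynyl-9-hydroxycyclodeca-2,6-dien-1-one
Conditions: MnO2 (excess), CH2Cl2, rt
Reagents that add atoms: none
Why: MnO2 oxidises the allylic C6 alcohol selectively and leaves the non-activated C8 alcohol, so both C6 epimers converge on one β-hydroxy enone.

**Step 14**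
Reactants: 18 (2E,6E,9R,10S)-3-{[(tert-butyldiphenylsilyl)oxy]methyl}-7-(dimethoxymethyl)-10-ethynyl-9-hydroxycyclodeca-2,6-dien-1-one; 19 3-methylbutanal
Product: 20 (1R,2R,3R,4E,8E)-5-{[(tert-butyldiphenylsilyl)oxy]methyl}-9-(dimethoxymethyl)-2-ethynyl-3-hydroxycyclodeca-4,8-dien-1-yl 3-methylbutanoate
Conditions: SmI2 (cat.), 3-methylbutanal (excess), THF, −10 °C
Reagents that add atoms: none
Why: In the Evans–Tishchenko reduction the samarium-bound hemiacetal of the C8 alcohol and 3-methylbutanal delivers hydride to the C6 ketone through a six-membered chair, which should give the 1,3-anti C6 alcohol (6R in germacrane numbering) and at the same time the C8 isovalerate.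

**Step 15**
Reactants: 20 (1R,2R,3R,4E,8E)-5-{[(tert-butyldiphenylsilyl)oxy]methyl}-9-(dimethoxymethyl)-2-ethynyl-3-hydroxycyclodeca-4,8-dien-1-yl 3-methylbutanoate
Product: 21 (1R,2R,3R,4E,8E)-5-{[(tert-butyldiphenylsilyl)oxy]methyl}-9-(dimethoxymethyl)-3-hydroxy-2-[1-(4,4,5,5-tetramethyl-1,3,2-dioxaborolan-2-yl)ethenyl]cyclodeca-4,8-dien-1-yl 3-methylbutanoate
Conditions: (SIMes)CuCl (SIMes = 1,3-dimesitylimidazolidin-2-ylidene; cat.), NaOtBu (cat.), B2pin2, MeOH, THF, rt
Reagents that add atoms: bis(pinacolato)diboron, CC1(C)OB(OC1(C)C)B1OC(C)(C)C(C)(C)O1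
Why: Copper-catalysed protoboration (syn copper–boryl addition to the terminal alkyne, then protonolysis by methanol) with a small N-mesityl carbene ligand should place boron on the internal carbon C11.

**Step 16**
Reactants: 21 (1R,2R,3R,4E,8E)-5-{[(tert-butyldiphenylsilyl)oxy]methyl}-9-(dimethoxymethyl)-3-hydroxy-2-[1-(4,4,5,5-tetramethyl-1,3,2-dioxaborolan-2-yl)ethenyl]cyclodeca-4,8-dien-1-yl 3-methylbutanoate
Product: 22 (1R,2S,3R,4E,8E)-3-acetoxy-5-{[(tert-butyldiphenylsilyl)oxy]methyl}-9-(dimethoxymethyl)-2-[1-(4,4,5,5-tetramethyl-1,3,2-dioxaborolan-2-yl)ethenyl]cyclodeca-4,8-dien-1-yl 3-methylbutanoate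
Conditions: Ac2O, pyridine, DMAP (cat.), CH2Cl2, 0 °C
Reagents that add atoms: acetic anhydride, CC(=O)OC(C)=O
Why: DMAP-catalysed acetylation of the allylic C6 alcohol occurs with retention and installs the leaving group for the π-allyl step.

**Step 17**
Reactants: 22 (1R,2S,3R,4E,8E)-3-acetoxy-5-{[(tert-butyldiphenylsilyl)oxy]methyl}-9-(dimethoxymethyl)-2-[1-(4,4,5,5-tetramethyl-1,3,2-dioxaborolan-2-yl)ethenyl]cyclodeca-4,8-dien-1-yl 3-methylbutanoate
Product: 24 (3aS,4R,6E,10E,11aR)-10-{[(tert-butyldiphenylsilyl)oxy]methyl}-6-(dimethoxymethyl)-3-methylidene-2-oxo-2,3,3a,4,5,8,9,11a-octahydrocyclodeca[b]furan-4-yl 3-methylbutanoate, via potassium carboxylate 23 (not isolated)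
Conditions: (IPr)CuCl (IPr = 1,3-bis(2,6-diisopropylphenyl)imidazol-2-ylidene; cat.), KOtBu (1 equiv), CO2 (1 atm), THF, 65 °C; then Pd(PPh3)4 (cat.), 45 °C
Reagents that add atoms: carbon dioxide, O=C=O
Why: Transmetalation of the C11 alkenylboronate to the copper tert-butoxide gives an alkenylcopper that inserts CO2, which forms the C11–C12 bond and the potassium carboxylate 23; zerovalent palladium then ionises the C6 allylic acetate with inversion to a C4–C5–C6 π-allyl complex, and the tethered carboxylate attacks C6 on the face opposite palladium to form the O–C6 bond. The closest known reaction types are the monovalent-copper-catalysed carboxylation of alkenylboronic esters with CO2 and the Tsuji–Trost lactonisation of allylic acetates by carboxylate nucleophiles. The γ-lactone closes in a 5-exo mode at the secondary allyl terminus C6, since attack at C4 would need a seven-membered ring and a fully substituted carbon. C6 is re-formed with net retention (double inversion), so the cis ring fusion is controlled by the acetate configuration set in step 14 and by the C7 centre that carries the tether. The step needs carboxylation to precede any allyl–alkenyl C–C coupling, which is secured by adding the palladium catalyst only after the boronate is consumed, and it needs the ring-cis C4=C5 geometry to survive, which the ten-membered ring holds in the anti-configured allyl terminus.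

**Step 18**
Reactants: 24 (3aS,4R,6E,10E,11aR)-10-{[(tert-butyldiphenylsilyl)oxy]methyl}-6-(dimethoxymethyl)-3-methylidene-2-oxo-2,3,3a,4,5,8,9,11a-octahydrocyclodeca[b]furan-4-yl 3-methylbutanoate
Product: 25 (3aS,4R,6E,10E,11aR)-6-formyl-10-(hydroxymethyl)-3-methylidene-2-oxo-2,3,3a,4,5,8,9,11a-octahydrocyclodeca[b]furan-4-yl 3-methylbutanoate
Conditions: 48% aq HF, MeCN, 0 °C to rt
Reagents that add atoms: water, O
Why: Aqueous HF should cleave the silyl ether and hydrolyse the allylic dimethyl acetal to the conjugated aldehyde in one operation (acidic global deprotection), without touching a stereocenter, the lactone or the ester.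

**Compound list**

1 | but-2-yne-1,4-diol | OCC#CCO | starting material
2 | 4-[(tert-butyldiphenylsilyl)oxy]but-2-yn-1-ol | OCC#CCO[Si](c1ccccc1)(c1ccccc1)C(C)(C)C | intermediate
3 | (Z)-4-[(tert-butyldiphenylsilyl)oxy]-3-iodobut-2-en-1-ol | OC/C=C(/CO[Si](c1ccccc1)(c1ccccc1)C(C)(C)C)I | intermediate
4 | (3-ethoxy-3-oxopropyl)zinc bromide | CCOC(=O)CC[Zn]Br | starting material
5 | ethyl (E)-4-{[(tert-butyldiphenylsilyl)oxy]methyl}-6-hydroxyhex-4-enoate | OC/C=C(/CO[Si](c1ccccc1)(c1ccccc1)C(C)(C)C)CCC(=O)OCC | intermediate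
6 | (E)-4-{[(tert-butyldiphenylsilyl)oxy]methyl}-6-hydroxyhex-4-enal | OC/C=C(/CO[Si](c1ccccc1)(c1ccccc1)C(C)(C)C)CCC=O | intermediate
7 | (E)-pent-2-en-4-yn-1-ol | OC/C=C/C#C | starting material
8 | [(2R,3R)-3-ethynyloxiran-2-yl]methanol | OC[C@H]1O[C@@H]1C#C | intermediate
9 | (2R,3S)-2-ethynyl-3-(iodomethyl)oxirane | IC[C@H]1O[C@@H]1C#C | intermediate
10 | N-methoxy-N-methyl-2-(triphenyl-λ5-phosphanylidene)acetamide | CON(C)C(=O)C=P(c1ccccc1)(c1ccccc1)c1ccccc1 | starting material
11 | {1-[(2R,3R)-3-ethynyloxiran-2-yl]-3-[methoxy(methyl)amino]-3-oxopropan-2-yl}triphenylphosphonium iodide (both epimers at the phosphonium-bearing carbon) | CON(C)C(=O)C(C[C@H]1O[C@@H]1C#C)[P+](c1ccccc1)(c1ccccc1)c1ccccc1.[I-] | intermediate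
12 | 3-[(2R,3R)-3-ethynyloxiran-2-yl]-N-methoxy-N-methyl-2-(triphenyl-λ5-phosphanylidene)propanamide | CON(C)C(=O)C(C[C@H]1O[C@@H]1C#C)=P(c1ccccc1)(c1ccccc1)c1ccccc1 | intermediate
13 | (2E,6E)-6-{[(tert-butyldiphenylsilyl)oxy]methyl}-2-{[(2R,3R)-3-ethynyloxiran-2-yl]methyl}-8-hydroxy-N-methoxy-N-methylocta-2,6-dienamide | OC/C=C(/CO[Si](c1ccccc1)(c1ccccc1)C(C)(C)C)CC/C=C(/C(=O)N(C)OC)C[C@H]1O[C@@H]1C#C | intermediate
14 | (2E,6E)-6-{[(tert-butyldiphenylsilyl)oxy]methyl}-2-{[(2R,3R)-3-ethynyloxiran-2-yl]methyl}-8-hydroxyocta-2,6-dienal | OC/C=C(/CO[Si](c1ccccc1)(c1ccccc1)C(C)(C)C)CC/C=C(/C=O)C[C@H]1O[C@@H]1C#C | intermediate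
15 | (2E,6E)-3-{[(tert-butyldiphenylsilyl)oxy]methyl}-7-(dimethoxymethyl)-8-[(2R,3R)-3-ethynyloxiran-2-yl]octa-2,6-dien-1-ol | OC/C=C(/CO[Si](c1ccccc1)(c1ccccc1)C(C)(C)C)CC/C=C(/C(OC)OC)C[C@H]1O[C@@H]1C#C | intermediate
16 | (2E,6E)-3-{[(tert-butyldiphenylsilyl)oxy]methyl}-7-(dimethoxymethyl)-8-[(2R,3R)-3-ethynyloxiran-2-yl]octa-2,6-dienal | O=C/C=C(/CO[Si](c1ccccc1)(c1ccccc1)C(C)(C)C)CC/C=C(/C(OC)OC)C[C@H]1O[C@@H]1C#C | intermediate
17 | (1R,2S,3S,4E,8E)-5-{[(tert-butyldiphenylsilyl)oxy]methyl}-9-(dimethoxymethyl)-2-ethynylcyclodeca-4,8-diene-1,3-diol (germacrane numbering 6S,7S,8R) | O[C@H]1/C=C(/CO[Si](c2ccccc2)(c2ccccc2)C(C)(C)C)CC/C=C(/C(OC)OC)C[C@@H](O)[C@@H]1C#C | intermediate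
18 | (2E,6E,9R,10S)-3-{[(tert-butyldiphenylsilyl)oxy]methyl}-7-(dimethoxymethyl)-10-ethynyl-9-hydroxycyclodeca-2,6-dien-1-one | O=C1/C=C(/CO[Si](c2ccccc2)(c2ccccc2)C(C)(C)C)CC/C=C(/C(OC)OC)C[C@@H](O)[C@@H]1C#C | intermediate
19 | 3-methylbutanal | CC(C)CC=O | starting material
20 | (1R,2R,3R,4E,8E)-5-{[(tert-butyldiphenylsilyl)oxy]methyl}-9-(dimethoxymethyl)-2-ethynyl-3-hydroxycyclodeca-4,8-dien-1-yl 3-methylbutanoate | O[C@@H]1/C=C(/CO[Si](c2ccccc2)(c2ccccc2)C(C)(C)C)CC/C=C(/C(OC)OC)C[C@@H](OC(=O)CC(C)C)[C@@H]1C#C | intermediate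
21 | (1R,2R,3R,4E,8E)-5-{[(tert-butyldiphenylsilyl)oxy]methyl}-9-(dimethoxymethyl)-3-hydroxy-2-[1-(4,4,5,5-tetramethyl-1,3,2-dioxaborolan-2-yl)ethenyl]cyclodeca-4,8-dien-1-yl 3-methylbutanoate | O[C@@H]1/C=C(/CO[Si](c2ccccc2)(c2ccccc2)C(C)(C)C)CC/C=C(/C(OC)OC)C[C@@H](OC(=O)CC(C)C)[C@@H]1C(=C)B3OC(C)(C)C(C)(C)O3 | intermediate
22 | (1R,2S,3R,4E,8E)-3-acetoxy-5-{[(tert-butyldiphenylsilyl)oxy]methyl}-9-(dimethoxymethyl)-2-[1-(4,4,5,5-tetramethyl-1,3,2-dioxaborolan-2-yl)ethenyl]cyclodeca-4,8-dien-1-yl 3-methylbutanoate | CC(=O)O[C@@H]1/C=C(/CO[Si](c2ccccc2)(c2ccccc2)C(C)(C)C)CC/C=C(/C(OC)OC)C[C@@H](OC(=O)CC(C)C)[C@@H]1C(=C)B3OC(C)(C)C(C)(C)O3 | intermediate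
23 | potassium 2-[(1S,2R,3E,7E,10R)-2-acetoxy-4-{[(tert-butyldiphenylsilyl)oxy]methyl}-8-(dimethoxymethyl)-10-(3-methylbutanoyloxy)cyclodeca-3,7-dien-1-yl]prop-2-enoate | CC(=O)O[C@@H]1/C=C(/CO[Si](c2ccccc2)(c2ccccc2)C(C)(C)C)CC/C=C(/C(OC)OC)C[C@@H](OC(=O)CC(C)C)[C@@H]1C(=C)C(=O)[O-].[K+] | intermediate
24 | (3aS,4R,6E,10E,11aR)-10-{[(tert-butyldiphenylsilyl)oxy]methyl}-6-(dimethoxymethyl)-3-methylidene-2-oxo-2,3,3a,4,5,8,9,11a-octahydrocyclodeca[b]furan-4-yl 3-methylbutanoate | O=C1O[C@@H]2/C=C(/CO[Si](c3ccccc3)(c3ccccc3)C(C)(C)C)CC/C=C(/C(OC)OC)C[C@@H](OC(=O)CC(C)C)[C@@H]2C1=C | intermediate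
25 | (3aS,4R,6E,10E,11aR)-6-formyl-10-(hydroxymethyl)-3-methylidene-2-oxo-2,3,3a,4,5,8,9,11a-octahydrocyclodeca[b]furan-4-yl 3-methylbutanoate | C=C1C(=O)O[C@@H]2/C=C(/CO)CC/C=C(/C=O)C[C@@H](OC(=O)CC(C)C)[C@H]12 | target

**Step count and risks**

Total step count: 18. Longest linear sequence: 15 steps (steps 1–4, then 8–18).

Steps most likely to fail:

Step 12. Intermolecular oligomerisation may outrun the ten-membered ring closure, or the allenylindium may react through its terminal carbon to give an allenyl carbinol. The fallback sets out from 16 and comes back at 17. The alkynyl epoxide of 16 would be opened by copper-catalysed SN2′ borylation (CuCl/Xantphos cat., KOtBu cat., B2pin2, MeOH, THF, 0 °C), which should give the isolable hydroxy allenylboronate (2E,6E,9R)-3-{[(tert-butyldiphenylsilyl)oxy]methyl}-7-(dimethoxymethyl)-9-hydroxy-12-(4,4,5,5-tetramethyl-1,3,2-dioxaborolan-2-yl)dodeca-2,6,10,11-tetraenal F1 with anti stereochemistry. Warming F1 at high dilution in toluene should then close the ring by intramolecular propargylboration of the aldehyde through a cyclic six-membered transition state, with the same net inversion at C7. Hydrolysis of the borate ester returns 17.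

Step 15. Boron may add to the terminal instead of the internal alkyne carbon. The fallback sets out from 20 and comes back at 21. Markovnikov hydrosilylation with Et3SiH and [Cp*Ru(MeCN)3]PF6 (cat.) in CH2Cl2 should give the internal alkenylsilane (1R,2R,3R,4E,8E)-5-{[(tert-butyldiphenylsilyl)oxy]methyl}-9-(dimethoxymethyl)-3-hydroxy-2-[1-(triethylsilyl)ethenyl]cyclodeca-4,8-dien-1-yl 3-methylbutanoate F2. Iododesilylation with N-iodosuccinimide in (CF3)2CHOH should give the alkenyl iodide (1R,2R,3R,4E,8E)-5-{[(tert-butyldiphenylsilyl)oxy]methyl}-9-(dimethoxymethyl)-3-hydroxy-2-(1-iodoethenyl)cyclodeca-4,8-dien-1-yl 3-methylbutanoate F3. Miyaura borylation of F3 (PdCl2(dppf), B2pin2, KOAc, dioxane, 80 °C) returns 21.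

Step 17. The alkenylcopper may couple with the allylic acetate (C–C bond formation) before it takes up CO2, or the acetate may be lost to the alkoxide base before palladium is added. The fallback sets out from 20 and comes back at 24, and gives up CO2 as the one-carbon unit. Palladium-catalysed cyclocarbonylation of the homopropargylic alcohol 20 (PdCl2(PPh3)2, SnCl2, CO, MeCN, 65 °C) should close the same α-methylene lactone through the existing C6 hydroxyl, forming O–C12 and C11–C12 and giving 24 directly. This fallback makes no compound outside the list (F0).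

**Further compounds**

F1 | step 12 | (2E,6E,9R)-3-{[(tert-butyldiphenylsilyl)oxy]methyl}-7-(dimethoxymethyl)-9-hydroxy-12-(4,4,5,5-tetramethyl-1,3,2-dioxaborolan-2-yl)dodeca-2,6,10,11-tetraenal (allene axis as set by anti SN2′ borylation) | [H]C(B1OC(C)(C)C(C)(C)O1)=[C@@]=C([H])[C@H](O)C/C(C(OC)OC)=C\CC/C(CO[Si](c1ccccc1)(c1ccccc1)C(C)(C)C)=C\C=O
F2 | step 15 | (1R,2R,3R,4E,8E)-5-{[(tert-butyldiphenylsilyl)oxy]methyl}-9-(dimethoxymethyl)-3-hydroxy-2-[1-(triethylsilyl)ethenyl]cyclodeca-4,8-dien-1-yl 3-methylbutanoate | O[C@@H]1/C=C(/CO[Si](c2ccccc2)(c2ccccc2)C(C)(C)C)CC/C=C(/C(OC)OC)C[C@@H](OC(=O)CC(C)C)[C@@H]1C(=C)[Si](CC)(CC)CC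
F3 | step 15 | (1R,2R,3R,4E,8E)-5-{[(tert-butyldiphenylsilyl)oxy]methyl}-9-(dimethoxymethyl)-3-hydroxy-2-(1-iodoethenyl)cyclodeca-4,8-dien-1-yl 3-methylbutanoate | O[C@@H]1/C=C(/CO[Si](c2ccccc2)(c2ccccc2)C(C)(C)C)CC/C=C(/C(OC)OC)C[C@@H](OC(=O)CC(C)C)[C@@H]1C(=C)I
F0 | step 17 | none | none
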